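# Synthesis plan for 3,3'-digalloylprocyanidin B2 by a coumarin (neoflavonoid) route

## The problem

3,3'-Digalloylprocyanidin B2 (27) consists of two (2R,3R)-epicatechin units joined by one bond from upper C4 (4R, the 4β bond, trans to the C3 oxygen) to lower C8; each C3 oxygen carries a galloyl ester and fourteen phenolic hydroxyl groups are free. The C4–C8 bond is the most crowded bond in the molecule, because C4 is doubly benzylic and sits between the ring A C5 oxygen, C3 and both ortho substituents (O1 and the C7 oxygen) of the lower ring A, and any coupling at this site must also tell lower C8 from C6. Of the five stereocentres the lower two can be bought with (−)-epicatechin, whereas the upper three are contiguous and can be set as a relay in which C4 directs C3 and C3 directs C2. The lower centres are too far from upper C4 to direct it, so the first upper centre needs reagent control. The C4–C8 bond heterolyses under acid, free catechol and pyrogallol rings oxidise, and gallate esters do not survive organolithium or hydride reagents; the phenols therefore stay benzylated until a final hydrogenolysis, the gallates are attached only after the last organometallic and hydride steps, and strong acid is avoided once the interflavan bond exists. The feature that opens the route is that upper C4 carries both lower C8 and the ring A carbon C4a, and that ring A, before ring C exists, is a symmetric phloroglucinol ring whose two carbons ortho to the O1 oxygen are equivalent. With C2 at the carboxyl oxidation level the upper unit is a 5,7-dioxygenated 4-arylcoumarin, whose C4–C4a bond can be closed from a 3,5-dioxygenated phenyl ester of an arylpropiolic acid in which C4 is still an alkyne carbon and the crowded C4–C8 bond is an ordinary aryl–alkyne bond.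

## Retrosynthesis

**Benzyl ethers and the two gallates.** The fourteen phenols of 27 are unmasked last by hydrogenolysis of the tetradeca-O-benzyl digallate 26. The lower gallate ester bond of 26 is cut to give alcohol 25 and acid 23; 25 comes from its lower silyl ether 24, and the upper gallate ester bond of 24 is cut to give alcohol 22 and a second molecule of 23. Carrying a gallate further back is ruled out by the organolithium and hydride steps. The two esters are attached one at a time, each from one molecule of 23, with the lower silyl ether as the differentiating element: the hindered upper C3 hydroxyl is acylated while it is the only free hydroxyl, so it can be forced with excess acid without any mixture of partly acylated products, and the easier lower hydroxyl follows after desilylation. The forward acylations must reach secondary hydroxyls next to aryl-bearing carbons, which a carbodiimide/DMAP esterification should do.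

**Upper ring C, O1–C2.** In 22 the upper O1–C2 bond is cut to give the open-chain phenol diol 21. This cut leaves the crowded C4–C8 bond alone and turns the 2,3-cis relationship into an SN2 problem at a benzylic carbinol. Because the ring closes with inversion, 21 must be the 1,2-anti diol. The forward Mitsunobu etherification has to stay bimolecular at an electron-rich benzylic carbon.

**C2–H and C2–aryl.** The carbinol hydrogen of 21 is removed to give α-hydroxy ketone 20, because the anti diol is what chelate-controlled hydride delivery next to the C3 hydroxyl provides. Ketone 20 is cut at the bond between C2 and the catechol ring and reconnected from the phenol oxygen to C2. This is the addition of aryllithium 17 (from bromide 16) to the 3-hydroxy dihydrocoumarin 15, whose leaving group is the ring A oxygen itself. The forward step must stop at the ketone.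

**C3–O and C4–H.** Removing the C3 hydroxyl of 15 gives dihydrocoumarin 13, and removing the C4 hydrogen of 13 gives coumarin 12. Both forward steps use the ring. The enolate of 13 is attacked anti to the very large C4 substituent, and the flat conjugated lactone 12 belongs to the class for which ligated copper hydride gives enantioselective 1,4-reduction. Setting C4 by hydride transfer, not by aryl transfer, is what allows the next cut.

**Key cut, C4–C4a.** Coumarin 12 is cut between C4 and the ring A carbon C4a, which opens the lactone ring to the 3,5-bis(benzyloxy)phenyl arylpropiolate 11. The neighbouring cuts are worse: cutting C4–C8 would need a coupling between a peri-flanked coumarin carbon and a di-ortho-substituted arene, or a cationic coupling with its C6/C8 ambiguity, and cutting only the ester C–O bond removes no ring carbon–carbon bond. In 11 the future C4 is an sp carbon already bonded to lower C8, and the ester arene has a mirror plane, so its two ortho carbons are identical. The forward gold-catalysed hydroarylation has no stereochemical task; it only has to make the arene carbon, not a neighbouring ether oxygen, attack the activated alkyne.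

**Ester and alkyne.** Ester 11 is cut at the acyl–oxygen bond into propiolic acid 9 and phenol 10. The two alkyne carbons of 9 go back, through acetylide 8 and dibromoalkene 7, to aldehyde 6 (Corey–Fuchs sequence), and the carboxyl carbon is introduced by carboxylation of 8. A Sonogashira coupling of a C8 halide with a propiolate ester would be shorter, but it would have to push an electron-rich di-ortho-substituted halide and a base-sensitive ynoate through the coupling.

**Lower unit.** Aldehyde 6 comes from bromide 4 by halogen–lithium exchange (aryllithium 5) and formylation. Bromide 4 comes from silyl ether 3 by bromination, which on benzylated epicatechin ethers selects C8. Ether 3 comes from tetra-O-benzyl epicatechin 2, and 2 from (−)-epicatechin 1. The whole lower skeleton and both its stereocentres are bought.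

## Roads not taken

**Alternative 1:** The cut is upper O1–C2, in a precursor whose future C4 carries two identical 2-hydroxy-4,6-bis(benzyloxy)phenyl rings, the cis-epoxide A1. Under mild acid one phenol oxygen would open the epoxide at benzylic C2 with inversion, closing ring C to give A2. The ring that cyclises becomes ring A and the other stays on C4 as the seed of the lower unit.
- Merits: C4 is not a stereocentre until the ring closes, so the crowded carbon is assembled without stereochemical demand. One stereospecific step sets 2,3-cis and, by choosing between two diastereotopic rings, C4 as well. For the upper unit this is clearly shorter than steps 9 to 13 of the chosen plan.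
- Weak points: the epoxide carbon is a 3,4-dialkoxybenzylic centre and opens with cationic character under acid, which threatens the inversion. The cis-epoxide must be made enantiopure next to a bulky diarylmethyl group, and the two rings must be discriminated well. Most seriously, A2 carries only a phloroglucinol ring on C4, so the complete lower ring C, its 2R,3R centres and its gallate must still be built by a second asymmetric flavan synthesis on a ring with two open nucleophilic positions.
- Comparison: the chosen plan gives up the shorter upper-unit sequence. In return the lower unit arrives complete and enantiopure from 1, and the key step has no positional or stereochemical choice to make.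

**Alternative 2:** The cut removes three bonds of the lower ring A (C8–C8a, C6–C7, C4a–C8a). Ring A is grown by benzannulation on an alkyne already attached to upper C4. Heating siloxyalkyne A3 with cyclobutenone A4 would give the pentasubstituted phenol A5 through the usual sequence of electrocyclic ring opening, [2+2] cycloaddition, second ring opening and 6π-electrocyclisation (Danheiser benzannulation).
- Merits: the interflavan bond is made as a C(sp3)–C(sp) bond and the arene is built around it, so the C6/C8 question cannot arise. The whole upper unit comes from epicatechin, with C4 set by 4β-selective substitution trans to C3. In upper-unit stereocontrol this road is better than the chosen plan, which must create all three centres.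
- Weak points: A3 is an ynol ether on a carbon that ionises easily and must survive 80–140 °C. A4 needs its own multistep synthesis. After the benzannulation the lower ring C must still be closed from the phenol and the arylpropynyl chain, with its two stereocentres set by reagent control far from any existing centre and three different oxygen protecting groups on the new ring.
- Comparison: two centres must be created there against three here. The chosen plan accepts the extra centre because its three are set as a relay with well-understood models and its building blocks are simple.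

**Alternative 3:** The same C4–C4a bond is cut together with O1–C2, at the aldehyde oxidation level. Phenol 10 would add through an ortho carbon to the iminium ion formed from enal A6 and a chiral secondary amine catalyst, and the phenol oxygen would close on the aldehyde to give lactol A7 with C4 set by the catalyst.
- Merits: C4 is created with its configuration in the bond-forming event, so steps 8 and 9 of the chosen plan collapse into one. No hindered hydride transfer is needed and the lower gallate is already in place. In step count to a C4-defined intermediate this road is better.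
- Weak points: the iminium ion of a β-aryl enal with a 2,6-dioxygenated electron-rich ring is a poor, shielded acceptor, and it must be attacked intermolecularly by a hindered nucleophile. The doubly activated benzylic bond can revert, which erodes selectivity. The C3 oxygen is harder to introduce next to a lactol than on a lactone enolate. The gallate ester forbids the aryllithium chemistry needed at C2.
- Comparison: the chosen plan sets against the shorter sequence an intramolecular ring closure on a substrate class where electron-rich arenes are the best case, and it moves the stereochemical task to a step that forms no carbon–carbon bond.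

Key step: step 8

## Assumptions and conventions

- Assumption: 3,5-bis(benzyloxy)phenol (10), 4-bromo-1,2-bis(benzyloxy)benzene (16) and 3,4,5-tris(benzyloxy)benzoic acid (23) are bought as such. They are the benzyl ethers of phloroglucinol, 4-bromocatechol and gallic acid.
- Assumption: (S)-DTBM-SEGPHOS is written in step 9 on the premise that it delivers hydride to the Si face of C4. If the sense on this substrate is the reverse, the (R)-ligand is used with no other change.
- Abbreviation: EC8 is the (2R,3R)-5,7-bis(benzyloxy)-2-[3,4-bis(benzyloxy)phenyl]-3-(tert-butyldimethylsilyloxy)chroman-8-yl group, the protected lower epicatechin unit bonded through C8. "Upper C2, C3, C4" are the flavan locants of the upper unit.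

## Route

Step 1
Reactants: 1 (−)-epicatechin
Product: 2 (2R,3R)-5,7,3',4'-tetra-O-benzylepicatechin
Conditions: BnBr, K2CO3, DMF, 0 °C → rt, under argon
Reagents that add atoms: benzyl bromide, BrCc1ccccc1
Why: Williamson etherification; carbonate deprotonates the four phenols but not the secondary C3 alcohol, and the mild base under inert gas leaves C2 unchanged.

Step 2
Reactants: 2 (2R,3R)-5,7,3',4'-tetra-O-benzylepicatechin
Product: 3 (2R,3R)-5,7,3',4'-tetra-O-benzyl-3-O-(tert-butyldimethylsilyl)epicatechin
Conditions: TBSCl, imidazole, DMF, rt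
Reagents that add atoms: tert-butyldimethylsilyl chloride, CC(C)(C)[Si](C)(C)Cl
Why: Standard silylation of a secondary alcohol; the TBS ether is needed to carry the lower C3 oxygen through the organolithium, enolate and hydride steps.

Step 3
Reactants: 3 (2R,3R)-5,7,3',4'-tetra-O-benzyl-3-O-(tert-butyldimethylsilyl)epicatechin
Product: 4 (2R,3R)-8-bromo-5,7,3',4'-tetra-O-benzyl-3-O-(tert-butyldimethylsilyl)epicatechin
Conditions: NBS, CH2Cl2, −78 °C → rt
Reagents that add atoms: N-bromosuccinimide, O=C1CCC(=O)N1Br
Why: Electrophilic aromatic bromination of the doubly oxygen-activated ring A; on benzylated epicatechin ethers monobromination with NBS takes place at C8 in preference to C6.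

Step 4
Reactants: 4 (2R,3R)-8-bromo-5,7,3',4'-tetra-O-benzyl-3-O-(tert-butyldimethylsilyl)epicatechin
Product: 6 (2R,3R)-8-formyl-5,7,3',4'-tetra-O-benzyl-3-O-(tert-butyldimethylsilyl)epicatechin, via 8-lithio arene 5 (not isolated)
Conditions: t-BuLi (2.1 equiv), THF, −78 °C; DMF; NH4Cl (aq)
Reagents that add atoms: N,N-dimethylformamide, CN(C)C=O
Why: Halogen–lithium exchange is faster at −78 °C than deprotonation of the benzyl ethers, and formylation of the aryllithium with DMF gives the aldehyde on work-up.

Step 5
Reactants: 6 (2R,3R)-8-formyl-5,7,3',4'-tetra-O-benzyl-3-O-(tert-butyldimethylsilyl)epicatechin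
Product: 7 (2R,3R)-8-(2,2-dibromovinyl)-5,7,3',4'-tetra-O-benzyl-3-O-(tert-butyldimethylsilyl)epicatechin
Conditions: CBr4, PPh3, Et3N, CH2Cl2, 0 °C
Reagents that add atoms: carbon tetrabromide, BrC(Br)(Br)Br
Why: First stage of the Corey–Fuchs reaction (dibromomethylenation by the ylide Ph3P=CBr2), which tolerates 2,6-dialkoxybenzaldehydes; Et3N buffers traces of HBr so the silyl ether is kept.

Step 6
Reactants: 7 (2R,3R)-8-(2,2-dibromovinyl)-5,7,3',4'-tetra-O-benzyl-3-O-(tert-butyldimethylsilyl)epicatechin
Product: 9 3-(EC8)prop-2-ynoic acid, via lithium acetylide 8 (not isolated)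
Conditions: n-BuLi (2.2 equiv), THF, −78 °C; CO2; 1 M HCl (aq), 0 °C
Reagents that add atoms: carbon dioxide, O=C=O
Why: Second stage of the Corey–Fuchs reaction (exchange, elimination and metalation to the lithium acetylide), followed by carboxylation of the acetylide; cold brief acidification frees the acid without decarboxylation.

Step 7
Reactants: 9 3-(EC8)prop-2-ynoic acid; 10 3,5-bis(benzyloxy)phenol
Product: 11 3,5-bis(benzyloxy)phenyl 3-(EC8)prop-2-ynoate
Conditions: DCC, DMAP (cat.), CH2Cl2, 0 °C → rt
Reagents that add atoms: none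
Why: Steglich esterification, the usual way to aryl arylpropiolates; the β-aryl group and the low temperature suppress conjugate addition of the phenol to the ynoate.

Step 8
Reactants: 11 3,5-bis(benzyloxy)phenyl 3-(EC8)prop-2-ynoate
Product: 12 5,7-bis(benzyloxy)-4-(EC8)-2H-chromen-2-one
Conditions: Ph3PAuNTf2 (5 mol %), ClCH2CH2Cl, 40–60 °C
Reagents that add atoms: none
Why: The cationic monovalent gold centre of Ph3PAuNTf2 binds the alkyne of 11, whose conjugate polarisation, reinforced by the electron-rich lower-unit ring, makes the carbon bearing that ring (future C4) the electrophilic end. An ortho carbon of the ester arene, which is ortho and para to the two benzyloxy groups, attacks this carbon anti to gold in a Friedel–Crafts sense (an ipso attack followed by 1,2-shift would give the same product); proton loss restores ring A and protodeauration of the vinylgold species releases 12 and the catalyst. The closest known reaction type is the gold- or palladium-catalysed intramolecular hydroarylation of aryl alkynoates to coumarins, which works best for esters of electron-rich phenols. The one ring formed, the lactone ring (O1, C2, C3, C4, C4a, C8a), closes in the 6-endo-dig mode; the 5-exo mode would require attack at the carbonyl-bearing alkyne carbon against the polarisation. No stereocentre is formed. The selectivity needed is positional only and is secured by the substrate: the two ortho carbons of the ester arene are identical by symmetry and the carbon between the benzyloxy groups cannot reach the alkyne. The crowded C4–C8 bond is already present, so the step only has to bring a planar arene carbon to a linear alkyne.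

Step 9
Reactants: 12 5,7-bis(benzyloxy)-4-(EC8)-2H-chromen-2-one
Product: 13 (4R)-5,7-bis(benzyloxy)-4-(EC8)chroman-2-one
Conditions: Cu(OAc)2·H2O (5 mol %), (S)-DTBM-SEGPHOS (5.5 mol %), (EtO)2MeSiH (1.2 equiv), t-BuOH, toluene, 0 °C → rt
Reagents that add atoms: none
Why: Asymmetric conjugate reduction by ligated CuH, a known reaction of 4-substituted coumarins; the bulky bisphosphine directs hydride to the Si face of C4 (4R), t-BuOH protonates the copper enolate, and the distant lower stereocentres are not expected to override the catalyst.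

Step 10
Reactants: 13 (4R)-5,7-bis(benzyloxy)-4-(EC8)chroman-2-one
Product: 15 (3R,4R)-5,7-bis(benzyloxy)-3-hydroxy-4-(EC8)chroman-2-one (3,4-trans), via potassium enolate 14 (not isolated)
Conditions: KN(SiMe3)2, THF, −78 °C; 2-(phenylsulfonyl)-3-phenyloxaziridine, −78 °C; AcOH
Reagents that add atoms: 2-(phenylsulfonyl)-3-phenyloxaziridine, O=S(=O)(c1ccccc1)N1OC1c1ccccc1
Why: Lactone enolate hydroxylation by an N-sulfonyloxaziridine; at −78 °C the enolate does not open to the ketene phenoxide, and the oxidant approaches C3 anti to the quasi-axial C4 aryl group, giving the 3,4-trans (3R) alcohol.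

Step 11
Reactants: 15 (3R,4R)-5,7-bis(benzyloxy)-3-hydroxy-4-(EC8)chroman-2-one; 16 4-bromo-1,2-bis(benzyloxy)benzene
Product: 20 (2R,3R)-1-[3,4-bis(benzyloxy)phenyl]-2-hydroxy-3-[2-hydroxy-4,6-bis(benzyloxy)phenyl]-3-(EC8)propan-1-one, via 3,4-bis(benzyloxy)phenyllithium 17 (not isolated), via trimethylsilyl ether lactone 18 (not isolated), via silylated keto phenoxide 19 (not isolated)
Conditions: TMSCl, imidazole, CH2Cl2, 0 °C, filtration and solvent switch to THF; 17 (from 16, n-BuLi, THF, −78 °C; 1.2 equiv), −78 °C; NH4Cl (aq); citric acid, MeOH, rt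
Reagents that add atoms: none
Why: The hydroxyl is masked in the flask as its trimethylsilyl ether; aryllithium addition to the aryl lactone (nucleophilic acyl substitution) gives, after collapse of the hemiketal alkoxide, a hindered electron-rich aryl ketone that should resist a second addition at −78 °C; mild acidic methanolysis then removes the trimethylsilyl group and leaves the secondary TBS ether.

Step 12
Reactants: 20 (2R,3R)-1-[3,4-bis(benzyloxy)phenyl]-2-hydroxy-3-[2-hydroxy-4,6-bis(benzyloxy)phenyl]-3-(EC8)propan-1-one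
Product: 21 (1S,2R,3R)-1-[3,4-bis(benzyloxy)phenyl]-3-[2-hydroxy-4,6-bis(benzyloxy)phenyl]-3-(EC8)propane-1,2-diol (1,2-anti)
Conditions: Zn(BH4)2, Et2O/CH2Cl2, −20 → 0 °C; NH4Cl (aq)
Reagents that add atoms: none
Why: Chelation-controlled reduction of an α-hydroxy ketone (Cram chelate model): zinc bridges the carbonyl and the neighbouring hydroxyl (future upper C3), and hydride enters from the side of the hydrogen on that carbon, away from the diarylmethyl group, giving the anti diol with the new carbinol centre S (future upper C2); any cyclic hemiketal formed with the ring A phenol is in equilibrium with the open ketone that is reduced.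

Step 13
Reactants: 21 (1S,2R,3R)-1-[3,4-bis(benzyloxy)phenyl]-3-[2-hydroxy-4,6-bis(benzyloxy)phenyl]-3-(EC8)propane-1,2-diol
Product: 22 5,7,3',4'-tetra-O-benzylepicatechin-(4β→8)-5,7,3',4'-tetra-O-benzyl-3-O-(tert-butyldimethylsilyl)epicatechin (upper unit 2R,3R,4R, 3-OH free; lower unit 2R,3R)
Conditions: PPh3, DIAD, THF, 0 °C → rt
Reagents that add atoms: none
Why: Intramolecular Mitsunobu etherification: the less hindered benzylic hydroxyl is activated as its oxyphosphonium ion and displaced by the ring A phenoxide (6-exo-tet, SN2, inversion), turning the S carbinol into 2R and giving the 2,3-cis-3,4-trans ring C; the neopentyl-like C3 hydroxyl is not activated.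

Step 14
Reactants: 22 5,7,3',4'-tetra-O-benzylepicatechin-(4β→8)-5,7,3',4'-tetra-O-benzyl-3-O-(tert-butyldimethylsilyl)epicatechin; 23 3,4,5-tris(benzyloxy)benzoic acid
Product: 24 3-O-[3,4,5-tris(benzyloxy)benzoyl]-5,7,3',4'-tetra-O-benzylepicatechin-(4β→8)-5,7,3',4'-tetra-O-benzyl-3-O-(tert-butyldimethylsilyl)epicatechin (upper gallate, lower silyl ether)
Conditions: 23 (2.5 equiv), DCC, DMAP (1 equiv), CH2Cl2, rt → 40 °C
Reagents that add atoms: none
Why: Steglich esterification; the upper C3 hydroxyl is the only free hydroxyl of 22, so excess acid and the acylpyridinium intermediate can drive this hindered acylation to completion without a second site competing, and O-acylation leaves the C3 configuration untouched.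

Step 15
Reactants: 24 3-O-[3,4,5-tris(benzyloxy)benzoyl]-5,7,3',4'-tetra-O-benzylepicatechin-(4β→8)-5,7,3',4'-tetra-O-benzyl-3-O-(tert-butyldimethylsilyl)epicatechin
Product: 25 3-O-[3,4,5-tris(benzyloxy)benzoyl]-5,7,3',4'-tetra-O-benzylepicatechin-(4β→8)-5,7,3',4'-tetra-O-benzylepicatechin (upper gallate, lower 3-OH free)
Conditions: TBAF, AcOH (1:1), THF, rt → 40 °C
Reagents that add atoms: none
Why: Fluoride cleavage of the secondary silyl ether; buffering with acetic acid keeps the medium non-basic, so the upper gallate ester should be neither cleaved nor transferred, and the benzyl ethers, the C4–C8 bond and all stereocentres are inert to these conditions.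

Step 16
Reactants: 25 3-O-[3,4,5-tris(benzyloxy)benzoyl]-5,7,3',4'-tetra-O-benzylepicatechin-(4β→8)-5,7,3',4'-tetra-O-benzylepicatechin; 23 3,4,5-tris(benzyloxy)benzoic acid
Product: 26 3,3'-bis-O-[3,4,5-tris(benzyloxy)benzoyl]-octa-O-benzyl procyanidin B2
Conditions: 23 (1.5 equiv), DCC, DMAP (cat.), CH2Cl2, rt
Reagents that add atoms: none
Why: Steglich esterification of the lower C3 hydroxyl, the less hindered of the two and a known acylation site of benzylated epicatechin; no stereocentre is involved.

Step 17
Reactants: 26 3,3'-bis-O-[3,4,5-tris(benzyloxy)benzoyl]-octa-O-benzyl procyanidin B2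
Product: 27 3,3'-digalloylprocyanidin B2
Conditions: H2 (1 atm), Pd(OH)2/C, THF/MeOH/H2O, rt
Reagents that add atoms: none
Why: Neutral hydrogenolysis of the fourteen benzyl ethers; the gallate esters, the pyran C–O bonds and the interflavan bond are expected to survive these conditions, and the product is isolated without acid or base.

## Compound list

1 | (−)-epicatechin, (2R,3R) | Oc1cc(O)c2c(c1)O[C@H](c1ccc(O)c(O)c1)[C@H](O)C2 | starting material
2 | (2R,3R)-5,7,3',4'-tetra-O-benzylepicatechin | c1c(OCc9ccccc9)cc(OCc9ccccc9)c2c1O[C@H](c4ccc(OCc9ccccc9)c(OCc9ccccc9)c4)[C@H](O)C2 | intermediate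
3 | (2R,3R)-5,7,3',4'-tetra-O-benzyl-3-O-(tert-butyldimethylsilyl)epicatechin | c1c(OCc9ccccc9)cc(OCc9ccccc9)c2c1O[C@H](c4ccc(OCc9ccccc9)c(OCc9ccccc9)c4)[C@H](O[Si](C)(C)C(C)(C)C)C2 | intermediate
4 | (2R,3R)-8-bromo-5,7,3',4'-tetra-O-benzyl-3-O-(tert-butyldimethylsilyl)epicatechin | Brc1c(OCc9ccccc9)cc(OCc9ccccc9)c2c1O[C@H](c4ccc(OCc9ccccc9)c(OCc9ccccc9)c4)[C@H](O[Si](C)(C)C(C)(C)C)C2 | intermediate
5 | 8-lithio derivative of 3 (EC8–Li), formed in the flask | [Li]c1c(OCc9ccccc9)cc(OCc9ccccc9)c2c1O[C@H](c4ccc(OCc9ccccc9)c(OCc9ccccc9)c4)[C@H](O[Si](C)(C)C(C)(C)C)C2 | intermediate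
6 | (2R,3R)-8-formyl-5,7,3',4'-tetra-O-benzyl-3-O-(tert-butyldimethylsilyl)epicatechin (EC8–CHO) | O=Cc1c(OCc9ccccc9)cc(OCc9ccccc9)c2c1O[C@H](c4ccc(OCc9ccccc9)c(OCc9ccccc9)c4)[C@H](O[Si](C)(C)C(C)(C)C)C2 | intermediate
7 | (2R,3R)-8-(2,2-dibromovinyl)-5,7,3',4'-tetra-O-benzyl-3-O-(tert-butyldimethylsilyl)epicatechin | BrC(Br)=Cc1c(OCc9ccccc9)cc(OCc9ccccc9)c2c1O[C@H](c4ccc(OCc9ccccc9)c(OCc9ccccc9)c4)[C@H](O[Si](C)(C)C(C)(C)C)C2 | intermediate
8 | lithium (EC8)acetylide, formed in the flask | [Li]C#Cc1c(OCc9ccccc9)cc(OCc9ccccc9)c2c1O[C@H](c4ccc(OCc9ccccc9)c(OCc9ccccc9)c4)[C@H](O[Si](C)(C)C(C)(C)C)C2 | intermediate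
9 | 3-(EC8)prop-2-ynoic acid | OC(=O)C#Cc1c(OCc9ccccc9)cc(OCc9ccccc9)c2c1O[C@H](c4ccc(OCc9ccccc9)c(OCc9ccccc9)c4)[C@H](O[Si](C)(C)C(C)(C)C)C2 | intermediate
10 | 3,5-bis(benzyloxy)phenol | Oc1cc(OCc2ccccc2)cc(OCc2ccccc2)c1 | starting material
11 | 3,5-bis(benzyloxy)phenyl 3-(EC8)prop-2-ynoate | O=C(C#Cc1c(OCc9ccccc9)cc(OCc9ccccc9)c2c1O[C@H](c4ccc(OCc9ccccc9)c(OCc9ccccc9)c4)[C@H](O[Si](C)(C)C(C)(C)C)C2)Oc1cc(OCc9ccccc9)cc(OCc9ccccc9)c1 | intermediate
12 | 5,7-bis(benzyloxy)-4-(EC8)-2H-chromen-2-one | O=C1C=C(c2c(OCc9ccccc9)cc(OCc9ccccc9)c3c2O[C@H](c4ccc(OCc9ccccc9)c(OCc9ccccc9)c4)[C@H](O[Si](C)(C)C(C)(C)C)C3)c2c(OCc9ccccc9)cc(OCc9ccccc9)cc2O1 | intermediate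
13 | (4R)-5,7-bis(benzyloxy)-4-(EC8)chroman-2-one | O=C1C[C@@H](c2c(OCc9ccccc9)cc(OCc9ccccc9)c3c2O[C@H](c4ccc(OCc9ccccc9)c(OCc9ccccc9)c4)[C@H](O[Si](C)(C)C(C)(C)C)C3)c2c(OCc9ccccc9)cc(OCc9ccccc9)cc2O1 | intermediate
14 | potassium enolate of 13, formed in the flask | [K+].[O-]C1=C[C@@H](c2c(OCc9ccccc9)cc(OCc9ccccc9)c3c2O[C@H](c4ccc(OCc9ccccc9)c(OCc9ccccc9)c4)[C@H](O[Si](C)(C)C(C)(C)C)C3)c2c(OCc9ccccc9)cc(OCc9ccccc9)cc2O1 | intermediate
15 | (3R,4R)-5,7-bis(benzyloxy)-3-hydroxy-4-(EC8)chroman-2-one (3,4-trans) | O=C1[C@H](O)[C@@H](c2c(OCc9ccccc9)cc(OCc9ccccc9)c3c2O[C@H](c4ccc(OCc9ccccc9)c(OCc9ccccc9)c4)[C@H](O[Si](C)(C)C(C)(C)C)C3)c2c(OCc9ccccc9)cc(OCc9ccccc9)cc2O1 | intermediate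
16 | 4-bromo-1,2-bis(benzyloxy)benzene | Brc1ccc(OCc2ccccc2)c(OCc2ccccc2)c1 | starting material
17 | 3,4-bis(benzyloxy)phenyllithium, formed in the flask | [Li]c1ccc(OCc2ccccc2)c(OCc2ccccc2)c1 | intermediate
18 | (3R,4R)-5,7-bis(benzyloxy)-3-(trimethylsilyloxy)-4-(EC8)chroman-2-one, formed in the flask | O=C1[C@H](O[Si](C)(C)C)[C@@H](c2c(OCc9ccccc9)cc(OCc9ccccc9)c3c2O[C@H](c4ccc(OCc9ccccc9)c(OCc9ccccc9)c4)[C@H](O[Si](C)(C)C(C)(C)C)C3)c2c(OCc9ccccc9)cc(OCc9ccccc9)cc2O1 | intermediate
19 | lithium phenoxide of the 2-O-trimethylsilyl ether of 20, formed in the flask | O=C(c1ccc(OCc9ccccc9)c(OCc9ccccc9)c1)[C@H](O[Si](C)(C)C)[C@@H](c2c(OCc9ccccc9)cc(OCc9ccccc9)c3c2O[C@H](c4ccc(OCc9ccccc9)c(OCc9ccccc9)c4)[C@H](O[Si](C)(C)C(C)(C)C)C3)c2c(OCc9ccccc9)cc(OCc9ccccc9)cc2[O-].[Li+] | intermediate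
20 | (2R,3R)-1-[3,4-bis(benzyloxy)phenyl]-2-hydroxy-3-[2-hydroxy-4,6-bis(benzyloxy)phenyl]-3-(EC8)propan-1-one | O=C(c1ccc(OCc9ccccc9)c(OCc9ccccc9)c1)[C@H](O)[C@@H](c2c(OCc9ccccc9)cc(OCc9ccccc9)c3c2O[C@H](c4ccc(OCc9ccccc9)c(OCc9ccccc9)c4)[C@H](O[Si](C)(C)C(C)(C)C)C3)c2c(OCc9ccccc9)cc(OCc9ccccc9)cc2O | intermediate
21 | (1S,2R,3R)-1-[3,4-bis(benzyloxy)phenyl]-3-[2-hydroxy-4,6-bis(benzyloxy)phenyl]-3-(EC8)propane-1,2-diol (1,2-anti) | O[C@@H](c1ccc(OCc9ccccc9)c(OCc9ccccc9)c1)[C@H](O)[C@@H](c2c(OCc9ccccc9)cc(OCc9ccccc9)c3c2O[C@H](c4ccc(OCc9ccccc9)c(OCc9ccccc9)c4)[C@H](O[Si](C)(C)C(C)(C)C)C3)c2c(OCc9ccccc9)cc(OCc9ccccc9)cc2O | intermediate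
22 | 5,7,3',4'-tetra-O-benzylepicatechin-(4β→8)-5,7,3',4'-tetra-O-benzyl-3-O-(tert-butyldimethylsilyl)epicatechin (upper 2R,3R,4R, 3-OH free; lower 2R,3R) | O[C@@H]1[C@@H](c2c(OCc9ccccc9)cc(OCc9ccccc9)c3c2O[C@H](c4ccc(OCc9ccccc9)c(OCc9ccccc9)c4)[C@H](O[Si](C)(C)C(C)(C)C)C3)c2c(OCc9ccccc9)cc(OCc9ccccc9)cc2O[C@@H]1c1ccc(OCc9ccccc9)c(OCc9ccccc9)c1 | intermediate
23 | 3,4,5-tris(benzyloxy)benzoic acid | OC(=O)c1cc(OCc2ccccc2)c(OCc2ccccc2)c(OCc2ccccc2)c1 | starting material
24 | 3-O-[3,4,5-tris(benzyloxy)benzoyl]-5,7,3',4'-tetra-O-benzylepicatechin-(4β→8)-5,7,3',4'-tetra-O-benzyl-3-O-(tert-butyldimethylsilyl)epicatechin (upper gallate, lower silyl ether) | O=C(O[C@@H]1[C@@H](c2c(OCc9ccccc9)cc(OCc9ccccc9)c3c2O[C@H](c4ccc(OCc9ccccc9)c(OCc9ccccc9)c4)[C@H](O[Si](C)(C)C(C)(C)C)C3)c2c(OCc9ccccc9)cc(OCc9ccccc9)cc2O[C@@H]1c1ccc(OCc9ccccc9)c(OCc9ccccc9)c1)c1cc(OCc9ccccc9)c(OCc9ccccc9)c(OCc9ccccc9)c1 | intermediate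
25 | 3-O-[3,4,5-tris(benzyloxy)benzoyl]-5,7,3',4'-tetra-O-benzylepicatechin-(4β→8)-5,7,3',4'-tetra-O-benzylepicatechin (upper gallate, lower 3-OH free) | O=C(O[C@@H]1[C@@H](c2c(OCc9ccccc9)cc(OCc9ccccc9)c3c2O[C@H](c4ccc(OCc9ccccc9)c(OCc9ccccc9)c4)[C@H](O)C3)c2c(OCc9ccccc9)cc(OCc9ccccc9)cc2O[C@@H]1c1ccc(OCc9ccccc9)c(OCc9ccccc9)c1)c1cc(OCc9ccccc9)c(OCc9ccccc9)c(OCc9ccccc9)c1 | intermediate
26 | 3,3'-bis-O-[3,4,5-tris(benzyloxy)benzoyl]-octa-O-benzyl procyanidin B2 | O=C(O[C@@H]1[C@@H](c2c(OCc9ccccc9)cc(OCc9ccccc9)c3c2O[C@H](c4ccc(OCc9ccccc9)c(OCc9ccccc9)c4)[C@H](OC(=O)c5cc(OCc9ccccc9)c(OCc9ccccc9)c(OCc9ccccc9)c5)C3)c2c(OCc9ccccc9)cc(OCc9ccccc9)cc2O[C@@H]1c1ccc(OCc9ccccc9)c(OCc9ccccc9)c1)c1cc(OCc9ccccc9)c(OCc9ccccc9)c(OCc9ccccc9)c1 | intermediate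
27 | 3,3'-digalloylprocyanidin B2 | O=C(O[C@@H]1[C@@H](c2c(O)cc(O)c3c2O[C@H](c2ccc(O)c(O)c2)[C@H](OC(=O)c2cc(O)c(O)c(O)c2)C3)c2c(O)cc(O)cc2O[C@@H]1c1ccc(O)c(O)c1)c1cc(O)c(O)c(O)c1 | target

## Step count and risk

Total step count: 17. Longest linear sequence: 17 steps (1 → 27). Compounds 10, 16 and 23 enter as purchased partners.

**Step 8 (key step).** The arene attack may be too slow, because only the minor ester rotamer places the ring near the alkyne and the alkyne carbon is screened by two ortho substituents. A flanking ether oxygen of the lower unit (the C7 benzyl ether or O1) may then add to the gold-activated alkyne, with transfer or loss of its alkyl group. Hydration of the ynoate by traces of water is a second drain.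

Fallback: the coumarin is assembled by cross-coupling, with the C4–C8 bond formed instead of C4–C4a; the sequence sets out from bromide 4 and comes back to the route at 12. Purchased 1-[2-hydroxy-4,6-bis(benzyloxy)phenyl]ethanone is condensed with diethyl carbonate (NaH, toluene, 100 °C) to 5,7-bis(benzyloxy)-4-hydroxycoumarin F1, which is converted with Tf2O/Et3N (CH2Cl2, −78 °C) into 5,7-bis(benzyloxy)-2-oxo-2H-chromen-4-yl trifluoromethanesulfonate F2. Bromide 4 is lithiated to 5 as in step 4 and transmetallated with ZnCl2 to the arylzinc chloride F3. Negishi coupling of F2 with F3 (Pd2(dba)3, SPhos, THF, 50 °C) would give 12, where the route is rejoined.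

**Step 9.** Hydride must reach a β-carbon that is shielded on both faces by the ortho substituents of the perpendicular lower-unit ring. Turnover may stop, facial selectivity may be poor if rotamers about C4–C8 interconvert slowly and respond differently to the catalyst, and excess silane may reduce the lactone carbonyl to the lactol.

Fallback: catalyst control is given up. Coumarin 12 is reduced by single-electron transfer from divalent samarium (SmI2, THF, t-BuOH, −78 °C), a small reductant indifferent to the shielding. This gives 13 together with its C4 epimer, (4S)-5,7-bis(benzyloxy)-4-(EC8)chroman-2-one F4. The two are diastereomers because of the lower unit and are separated by chromatography. The route is rejoined at 13, at the cost of the material in F4.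

**Step 11.** The ketone released when the tetrahedral intermediate collapses may take up a second aryllithium, or be enolised by it at the carbinol carbon. Incomplete silylation would leave an alkoxide that can transfer the acyl group between molecules.

Fallback: the acyl donor is changed from the lactone to an N-methoxy-N-methylamide. Lactone 15 is opened with Me(MeO)NH·HCl and AlMe3 (CH2Cl2, 0 °C → rt) to (2R,3R)-2-hydroxy-3-[2-hydroxy-4,6-bis(benzyloxy)phenyl]-N-methoxy-N-methyl-3-(EC8)propanamide F5. Treatment of F5 with excess 17 (3.5 equiv, THF, −78 → 0 °C; the first two equivalents deprotonate the phenol and the hydroxyl) forms a chelated adduct that cannot add again and gives 20 on work-up, where the route is rejoined.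

**Step 13.** The oxyphosphonium ion sits on a 3,4-dialkoxybenzylic carbon and may ionise before the phenoxide arrives, with loss of clean inversion at C2. The free C3 hydroxyl may also displace it to give an epoxide.

Fallback: ring closure through a neighbouring-group-bound intermediate in place of the phosphonium ion, setting out from diol 21 and coming back at 22. Diol 21 is treated with HC(OEt)3 and PPTS (ClCH2CH2Cl, rt → 55 °C) to form the cyclic orthoformate F6 across the two hydroxyls. On warming it ionises to the dioxolanylium ion, which the ring A phenol opens at C2 anti to the departing oxygen (inversion) while the C3 oxygen stays tied up. This gives the upper 3-O-formate F7. Methanolysis (K2CO3, MeOH, 0 °C) then gives 22, where the route is rejoined.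

## Further compounds

F1 | step 8 | 5,7-bis(benzyloxy)-4-hydroxy-2H-chromen-2-one | O=C1C=C(O)c2c(OCc3ccccc3)cc(OCc3ccccc3)cc2O1
F2 | step 8 | 5,7-bis(benzyloxy)-2-oxo-2H-chromen-4-yl trifluoromethanesulfonate | O=C1C=C(OS(=O)(=O)C(F)(F)F)c2c(OCc3ccccc3)cc(OCc3ccccc3)cc2O1
F3 | step 8 | (EC8)zinc chloride | Cl[Zn]c1c(OCc9ccccc9)cc(OCc9ccccc9)c2c1O[C@H](c4ccc(OCc9ccccc9)c(OCc9ccccc9)c4)[C@H](O[Si](C)(C)C(C)(C)C)C2
F4 | step 9 | (4S)-5,7-bis(benzyloxy)-4-(EC8)chroman-2-one | O=C1C[C@H](c2c(OCc9ccccc9)cc(OCc9ccccc9)c3c2O[C@H](c4ccc(OCc9ccccc9)c(OCc9ccccc9)c4)[C@H](O[Si](C)(C)C(C)(C)C)C3)c2c(OCc9ccccc9)cc(OCc9ccccc9)cc2O1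
F5 | step 11 | (2R,3R)-2-hydroxy-3-[2-hydroxy-4,6-bis(benzyloxy)phenyl]-N-methoxy-N-methyl-3-(EC8)propanamide | CON(C)C(=O)[C@H](O)[C@@H](c2c(OCc9ccccc9)cc(OCc9ccccc9)c3c2O[C@H](c4ccc(OCc9ccccc9)c(OCc9ccccc9)c4)[C@H](O[Si](C)(C)C(C)(C)C)C3)c2c(OCc9ccccc9)cc(OCc9ccccc9)cc2O
F6 | step 13 | cyclic orthoformate of 21: (4S,5R)-4-[3,4-bis(benzyloxy)phenyl]-2-ethoxy-5-[(R)-(2-hydroxy-4,6-bis(benzyloxy)phenyl)(EC8)methyl]-1,3-dioxolane, epimers at the orthoester carbon | CCOC1O[C@@H](c5ccc(OCc9ccccc9)c(OCc9ccccc9)c5)[C@H](O1)[C@@H](c2c(OCc9ccccc9)cc(OCc9ccccc9)c3c2O[C@H](c4ccc(OCc9ccccc9)c(OCc9ccccc9)c4)[C@H](O[Si](C)(C)C(C)(C)C)C3)c2c(OCc9ccccc9)cc(OCc9ccccc9)cc2O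
F7 | step 13 | upper 3-O-formate of 22 | O=CO[C@@H]1[C@@H](c2c(OCc9ccccc9)cc(OCc9ccccc9)c3c2O[C@H](c4ccc(OCc9ccccc9)c(OCc9ccccc9)c4)[C@H](O[Si](C)(C)C(C)(C)C)C3)c2c(OCc9ccccc9)cc(OCc9ccccc9)cc2O[C@@H]1c1ccc(OCc9ccccc9)c(OCc9ccccc9)c1
A1 | alternative 1 | (2R,3S)-2-[bis(2-hydroxy-4,6-bis(benzyloxy)phenyl)methyl]-3-[3,4-bis(benzyloxy)phenyl]oxirane (cis) | Oc1cc(OCc9ccccc9)cc(OCc9ccccc9)c1C(c1c(O)cc(OCc9ccccc9)cc1OCc9ccccc9)[C@H]1O[C@H]1c1ccc(OCc9ccccc9)c(OCc9ccccc9)c1
A2 | alternative 1 | 4β-[2-hydroxy-4,6-bis(benzyloxy)phenyl]-5,7,3',4'-tetra-O-benzylepicatechin | O[C@@H]1[C@@H](c2c(OCc9ccccc9)cc(OCc9ccccc9)cc2O)c2c(OCc9ccccc9)cc(OCc9ccccc9)cc2O[C@@H]1c1ccc(OCc9ccccc9)c(OCc9ccccc9)c1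
A3 | alternative 2 | 4β-[(triisopropylsilyloxy)ethynyl]-5,7,3',4'-tetra-O-benzyl-3-O-(tert-butyldimethylsilyl)epicatechin | CC(C)(C)[Si](C)(C)O[C@@H]1[C@@H](C#CO[Si](C(C)C)(C(C)C)C(C)C)c2c(OCc9ccccc9)cc(OCc9ccccc9)cc2O[C@@H]1c1ccc(OCc9ccccc9)c(OCc9ccccc9)c1
A4 | alternative 2 | 3-(benzyloxy)-4-{3-[3,4-bis(benzyloxy)phenyl]prop-2-yn-1-yl}cyclobut-2-en-1-one (racemic) | O=C1C=C(OCc2ccccc2)C1CC#Cc1ccc(OCc2ccccc2)c(OCc2ccccc2)c1
A5 | alternative 2 | upper flavan bearing at C4 the new phenol ring (lower ring A) with its arylpropynyl side chain | CC(C)(C)[Si](C)(C)O[C@@H]1[C@@H](c2c(O[Si](C(C)C)(C(C)C)C(C)C)cc(OCc9ccccc9)c(CC#Cc3ccc(OCc9ccccc9)c(OCc9ccccc9)c3)c2O)c2c(OCc9ccccc9)cc(OCc9ccccc9)cc2O[C@@H]1c1ccc(OCc9ccccc9)c(OCc9ccccc9)c1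
A6 | alternative 3 | (E)-3-[(2R,3R)-5,7,3',4'-tetra-O-benzyl-3-O-(3,4,5-tris(benzyloxy)benzoyl)epicatechin-8-yl]prop-2-enal | O=C/C=C/c1c(OCc9ccccc9)cc(OCc9ccccc9)c2c1O[C@H](c4ccc(OCc9ccccc9)c(OCc9ccccc9)c4)[C@H](OC(=O)c5cc(OCc9ccccc9)c(OCc9ccccc9)c(OCc9ccccc9)c5)C2
A7 | alternative 3 | (4R)-5,7-bis(benzyloxy)-4-[(2R,3R)-5,7,3',4'-tetra-O-benzyl-3-O-(3,4,5-tris(benzyloxy)benzoyl)epicatechin-8-yl]chroman-2-ol, anomeric mixture | OC1C[C@@H](c2c(OCc9ccccc9)cc(OCc9ccccc9)c3c2O[C@H](c4ccc(OCc9ccccc9)c(OCc9ccccc9)c4)[C@H](OC(=O)c5cc(OCc9ccccc9)c(OCc9ccccc9)c(OCc9ccccc9)c5)C3)c2c(OCc9ccccc9)cc(OCc9ccccc9)cc2O1
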